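The numbers in the tables were generated by integration from invented constants, and the scatter is random.

How much starting material does Wednesday's flask still hold at 7.0 h? There the partner is the limiting reagent, since its charge is smaller than that of the starting material. The useful count is therefore how many powers of ten the partner falls in that time.

| setting | Monday's | Saturday's | Thursday's | Wednesday's |
|---|---|---|---|---|
| starting material | 300 mM | 120 mM | 300 mM | 1500 mM |
| partner | 360 mM | 180 mM | 360 mM | 360 mM |
| free catalyst | 24.0 mM | 24.0 mM | 36.0 mM | 24.0 mM |
| time |  |  |  | 7.0 h |

| run | time / h | [starting material] / mM |
|---|---|---|
| Monday's run | 1.2 | 208 |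
| Monday's run | 2.3 | 150 |
| Monday's run | 3.5 | 108 |
| Monday's run | 4.7 | 80 |
| Monday's run | 5.8 | 56 |
| Monday's run | 7.0 | 38 |
| Saturday's run | 1.2 | 90 |
| Saturday's run | 2.3 | 64 |
| Saturday's run | 3.5 | 45 |
| Saturday's run | 4.7 | 27 |
| Saturday's run | 5.8 | 23 |
| Saturday's run | 7.0 | 21 |
| Thursday's run | 1.2 | 179 |
| Thursday's run | 2.3 | 117 |
| Thursday's run | 3.5 | 67 |
| Thursday's run | 4.7 | 36 |
| Thursday's run | 5.8 | 17 |
| Thursday's run | 7.0 | 7 |

(standard deviation of a reading: 3 mM)

1. how the opening rate goes with [free catalyst] round the charge of the Monday's run: the exponent of the rate at two percent of starting material gone to target
2. the Saturday's run starts with 180 mM less of starting material and of partner than the Monday's run, and with no target. Compared where both hold the same amount of starting material, once fifteen percent of what the Saturday's run was charged with has turned into target, is the Saturday's run faster, slower or alike (within a tenth)?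
3. starting material in the Wednesday's run at 7.0 h, as a share of the starting material charged

- Overall: starting material + partner -> target, with free catalyst as catalyst.
- Constant volume, constant temperature.
- A reading of a species includes what of it is bound.
- "The second partner" is partner.
- An order is taken over about fifteen percent of the charge, up and down.

Monday's run supplies the scale. Over its first 1.2 h, c(starting material) falls at 76.7 mM h⁻¹, with mean values near 254 mM of starting material and 314 mM of partner. Dividing that rate by both concentrations and multiplying by Wednesday's charges puts the opening slope of Wednesday's curve near 519 mM h⁻¹. This is an estimate, borrowed from Monday's charge of 300 mM of starting material.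

Next comes the level. Each target takes one of each reagent, so once 360 mM of each has turned, Wednesday's flask holds 1140 mM of starting material, 76.0 % of its charge.

Then comes the knee. Near that level c(starting material) is nearly constant, so this reckoning lets the partner decay in a pseudo-first-order way, with a log-slope of 1.10 h⁻¹. That gives 2.10 h as the decade time, the hours in which the partner falls by one power of ten. This reckoning puts the knee of Wednesday's curve near this time. The asked time holds 3.34 decades, so this reckoning commits to the level, 76.0 %.

Saturday's and Monday's runs share an excess of partner of 60.0 mM, so at equal starting material they hold equal partner, and this reckoning expects them to be alike.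

The forecast gives 0.8 for the catalyst exponent, alike for Saturday against Monday, and 80 % for Wednesday, which is higher than the level reckoned here. Its ground for Wednesday is that “About 310 mM is consumed”.

The flask gives an exponent of 0.37, the answer alike with a rate ratio of 1.0, and 76.1 % for Wednesday.

    free catalyst + starting material → catalyst-substrate complex (60.12 M⁻¹ h⁻¹)
    catalyst-substrate complex + partner → loaded catalyst (18.47 M⁻¹ h⁻¹)
    loaded catalyst → target + free catalyst (7.668 h⁻¹)
    free catalyst + impurity → spent catalyst
    starting material + partner → target (0.5580 M⁻¹ h⁻¹)

At 76.1 % of its charge, Wednesday's flask holds by the balance 0.850 mM of partner at 7.0 h, bound forms counted. That is 2.63 decades, and a mean decade time of 2.66 h, longer than the reckoned 2.10 h. The step from starting material and partner to target, which needs no catalyst, carries Wednesday's flask this close to its level. Wednesday's run without that step stands at 84.9 % at 7.0 h, holding 133 mM of partner, bound forms counted. That is 0.433 decades, a mean decade time of 16.2 h.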